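**Retrosynthetic overview**
1. Late stage: free the catechol by Si–O cleavage. Cut the aryl–prenyl bond at C3 (ArBr → ArLi + prenyl bromide).
2. Ring B (cyclopentane): cut C6a–C7. This bond comes from an intramolecular Friedel–Crafts acylation of a cis-2-arylcyclobutanecarboxylic acid, and the C=O is then reduced to CH2.
3. Catechol aryl–C2 bond: Cu-catalysed strain-release homoconjugate addition of an aryl Grignard reagent to a 2-aryl-4,4-dimethylbicyclo[1.1.0]butane-1-carboxylate. Cleavage of the central bond leaves cyclobutane C.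
4. Bicyclobutane: both three-membered rings close together when the Rh(II) carbene of an (E)-2-diazo-3,3-dimethyl-5-arylpent-4-enoate adds enantioselectively to its own alkene. The diazo ester comes from a Heck coupling followed by diazo transfer.
5. Ring order: bicyclo[1.1.0]butane (two rings at once) → cyclobutane C → cyclopentane B. Both arenes are bought.

The enantiomer of Rh2(NTTL)4 that gives the (1R,2R,3R)-bicyclobutane 7 is chosen by trial.

**Step 1**
Reactants: 1 3,3-dimethylpent-4-enoic acid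
Product: 2 tert-butyl 3,3-dimethylpent-4-enoate
Conditions: Boc2O (1.3 equiv), DMAP (0.2 equiv), t-BuOH, 30 °C
Reagents that add atoms: di-tert-butyl dicarbonate, CC(C)(C)OC(=O)OC(=O)OC(C)(C)C
Why: DMAP-catalysed mixed-anhydride esterification installs the bulky tert-butyl ester, which later shields the carbonyl from the Grignard reagent and leaves under acid; no stereocentre is formed.

**Step 2**
Reactants: 2 tert-butyl 3,3-dimethylpent-4-enoate; 3 1-bromo-3,5-dimethoxybenzene
Product: 4 tert-butyl (E)-5-(3,5-dimethoxyphenyl)-3,3-dimethylpent-4-enoate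
Conditions: Pd(OAc)2 (2 mol %), P(o-tol)3 (6 mol %), Et3N, DMF, 100 °C
Reagents that add atoms: none
Why: Mizoroki–Heck reaction in which aryl-Pd adds to the free CH2 terminus and, because the allylic carbon is quaternary, β-hydride elimination can only give the conjugated (E)-styrene.

**Step 3**
Reactants: 4 tert-butyl (E)-5-(3,5-dimethoxyphenyl)-3,3-dimethylpent-4-enoate
Product: 6 tert-butyl (E)-2-diazo-5-(3,5-dimethoxyphenyl)-3,3-dimethylpent-4-enoate, via trifluoroacetyl ester 5 (not isolated)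
Conditions: LiHMDS, THF, −78 °C; CF3CO2CH2CF3; aq. HCl work-up; then MsN3, Et3N, H2O (1 equiv), MeCN, rt
Reagents that add atoms: methanesulfonyl azide, CS(=O)(=O)N=[N+]=[N-]; 2,2,2-trifluoroethyl trifluoroacetate, O=C(OCC(F)(F)F)C(F)(F)F (its CF3CO group is found only in 5)
Why: Danheiser detrifluoroacetylative diazo transfer (Regitz type), in which transient trifluoroacetylation makes the unactivated α-carbon nucleophilic enough to attack the sulfonyl azide and the CF3CO group leaves on the sulfonamide nitrogen.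

**Step 4**
Reactants: 6 tert-butyl (E)-2-diazo-5-(3,5-dimethoxyphenyl)-3,3-dimethylpent-4-enoate
Product: 7 tert-butyl (1R,2R,3R)-2-(3,5-dimethoxyphenyl)-4,4-dimethylbicyclo[1.1.0]butane-1-carboxylate (aryl exo)
Conditions: Rh2(NTTL)4 (0.5 mol %) of the handedness that delivers 7, toluene, −78 °C, slow addition of 6; quick filtration through Et3N-deactivated silica
Reagents that add atoms: none
Why: Rh(II)-carbene intramolecular cyclopropanation (the enantioselective bicyclobutanation known for (E)-2-diazo-5-arylpent-4-enoates), in which the carbene carbon adds across the styrene C=C so that both three-membered rings close at once, the chiral carboxylate pocket selects the alkene face and sets C1, C2 and C3 together, the E geometry puts the aryl group exo, and the quaternary C3 of 6 removes the usual β-hydride-shift side reaction.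

**Step 5**
Reactants: 8 4-bromobenzene-1,2-diol
Product: 9 4-bromo-1,2-bis(triisopropylsilyloxy)benzene
Conditions: TIPSCl (2.4 equiv), imidazole (5 equiv), DMF, 40 °C
Reagents that add atoms: chlorotriisopropylsilane, CC(C)[Si](Cl)(C(C)C)C(C)C
Why: Standard silyl ether formation; aryl TIPS ethers survive Grignard formation, TFA, NBS and n-BuLi and leave with fluoride.

**Step 6**
Reactants: 7 tert-butyl (1R,2R,3R)-2-(3,5-dimethoxyphenyl)-4,4-dimethylbicyclo[1.1.0]butane-1-carboxylate; 9 4-bromo-1,2-bis(triisopropylsilyloxy)benzene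
Product: 12 tert-butyl (1S,2S,3S)-3-[3,4-bis(triisopropylsilyloxy)phenyl]-2-(3,5-dimethoxyphenyl)-4,4-dimethylcyclobutane-1-carboxylate (ester cis to the C2 aryl; the two aryl groups trans), via arylmagnesium bromide 10 (not isolated), via magnesium enolate 11 (not isolated)
Conditions: 9, Mg, THF, 50 °C; then CuBr·SMe2 (30 mol %), PBu3, 7, THF, −20 °C → rt; BHT, −78 °C; aq. work-up
Reagents that add atoms: magnesium, [Mg] (found only in 10 and 11)
Why: Cu-catalysed strain-release homoconjugate addition, in which the aryl-copper species attacks bridgehead C3 from outside the central bond with inversion and therefore anti to the exo aryl group (aryl/aryl trans), and the bulky phenol protonates enolate 11 kinetically from the face away from the neighbouring dimethoxyphenyl group, leaving the ester cis to it.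

**Step 7**
Reactants: 12 tert-butyl (1S,2S,3S)-3-[3,4-bis(triisopropylsilyloxy)phenyl]-2-(3,5-dimethoxyphenyl)-4,4-dimethylcyclobutane-1-carboxylate
Product: 15 (2S,2aR,7aS)-2-[3,4-bis(triisopropylsilyloxy)phenyl]-4,6-dimethoxy-1,1-dimethyl-2,2a,7,7a-tetrahydro-1H-cyclobuta[a]indene, via carboxylic acid 13 (not isolated), via indanone 14 (not isolated)
Conditions: TFA/CH2Cl2 (1:3), 0 °C → rt; TFAA (1.3 equiv), 0 °C → rt; then Et3SiH (4 equiv), rt
Reagents that add atoms: none
Why: Acidolysis of the tert-butyl ester, TFAA-mediated intramolecular Friedel–Crafts acylation ortho/para to the two OMe groups (only the cis acid can close, so the ring fusion is necessarily cis, and the two ortho positions are equivalent) and Et3SiH/TFA ionic hydrogenation of the electron-rich aryl ketone 14 to CH2 run in one flask without touching the three stereocentres.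

**Step 8**
Reactants: 15 (2S,2aR,7aS)-2-[3,4-bis(triisopropylsilyloxy)phenyl]-4,6-dimethoxy-1,1-dimethyl-2,2a,7,7a-tetrahydro-1H-cyclobuta[a]indene
Product: 16 (2S,2aR,7aS)-3-bromo-2-[3,4-bis(triisopropylsilyloxy)phenyl]-4,6-dimethoxy-1,1-dimethyl-2,2a,7,7a-tetrahydro-1H-cyclobuta[a]indene
Conditions: NBS (1.0 equiv), CH2Cl2, −40 → 0 °C, dark
Reagents that add atoms: N-bromosuccinimide, O=C1CCC(=O)N1Br
Why: Electrophilic aromatic bromination, in which the resorcinol-type ring is far more nucleophilic than the bis-silyloxy ring and NBS takes the position para to one OMe and ortho to the other (C3) rather than the site flanked by both OMe groups.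

**Step 9**
Reactants: 16 (2S,2aR,7aS)-3-bromo-2-[3,4-bis(triisopropylsilyloxy)phenyl]-4,6-dimethoxy-1,1-dimethyl-2,2a,7,7a-tetrahydro-1H-cyclobuta[a]indene
Product: 18 (2S,2aR,7aS)-2-[3,4-bis(triisopropylsilyloxy)phenyl]-4,6-dimethoxy-1,1-dimethyl-3-(3-methylbut-2-en-1-yl)-2,2a,7,7a-tetrahydro-1H-cyclobuta[a]indene, via aryllithium 17 (not isolated)
Conditions: n-BuLi (1.1 equiv), THF, −78 °C; prenyl bromide (2 equiv), −78 °C → rt
Reagents that add atoms: prenyl bromide (1-bromo-3-methylbut-2-ene), CC(C)=CCBr; n-butyllithium, [Li]CCCC (its Li is found only in 17)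
Why: Bromine–lithium exchange gives the OMe-chelated aryllithium 17, which is alkylated by prenyl bromide in an SN2 reaction at the primary carbon.

**Step 10**
Reactants: 18 (2S,2aR,7aS)-2-[3,4-bis(triisopropylsilyloxy)phenyl]-4,6-dimethoxy-1,1-dimethyl-3-(3-methylbut-2-en-1-yl)-2,2a,7,7a-tetrahydro-1H-cyclobuta[a]indene
Product: 19 4-[(2S,2aR,7aS)-4,6-dimethoxy-1,1-dimethyl-3-(3-methylbut-2-en-1-yl)-2,2a,7,7a-tetrahydro-1H-cyclobuta[a]inden-2-yl]benzene-1,2-diol (CNP0201781.1)
Conditions: TBAF (2.4 equiv), AcOH (2.6 equiv), THF, 0 °C, Ar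
Reagents that add atoms: none
Why: Fluoride-induced Si–O cleavage buffered with AcOH frees the catechol under non-basic, non-oxidising conditions that leave the prenyl alkene, the methyl ethers and the stereocentres untouched.

**Compound list**
1 | 3,3-dimethylpent-4-enoic acid | C=CC(C)(C)CC(=O)O | starting material
2 | tert-butyl 3,3-dimethylpent-4-enoate | C=CC(C)(C)CC(=O)OC(C)(C)C | intermediate
3 | 1-bromo-3,5-dimethoxybenzene | COc1cc(Br)cc(OC)c1 | starting material
4 | tert-butyl (E)-5-(3,5-dimethoxyphenyl)-3,3-dimethylpent-4-enoate | COc1cc(/C=C/C(C)(C)CC(=O)OC(C)(C)C)cc(OC)c1 | intermediate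
5 | tert-butyl (E)-5-(3,5-dimethoxyphenyl)-3,3-dimethyl-2-(trifluoroacetyl)pent-4-enoate (racemic, keto/enol) | COc1cc(/C=C/C(C)(C)C(C(=O)C(F)(F)F)C(=O)OC(C)(C)C)cc(OC)c1 | intermediate
6 | tert-butyl (E)-2-diazo-5-(3,5-dimethoxyphenyl)-3,3-dimethylpent-4-enoate | COc1cc(/C=C/C(C)(C)C(=[N+]=[N-])C(=O)OC(C)(C)C)cc(OC)c1 | intermediate
7 | tert-butyl (1R,2R,3R)-2-(3,5-dimethoxyphenyl)-4,4-dimethylbicyclo[1.1.0]butane-1-carboxylate (aryl exo) | CC(C)(C)OC(=O)[C@@]12[C@@H](c3cc(OC)cc(OC)c3)[C@@H]1C2(C)C | intermediate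
8 | 4-bromobenzene-1,2-diol | Oc1ccc(Br)cc1O | starting material
9 | 4-bromo-1,2-bis(triisopropylsilyloxy)benzene | Brc1ccc(O[Si](C(C)C)(C(C)C)C(C)C)c(O[Si](C(C)C)(C(C)C)C(C)C)c1 | intermediate
10 | [3,4-bis(triisopropylsilyloxy)phenyl]magnesium bromide | Br[Mg]c1ccc(O[Si](C(C)C)(C(C)C)C(C)C)c(O[Si](C(C)C)(C(C)C)C(C)C)c1 | intermediate
11 | bromomagnesium enolate of 12 (C1 planar; the two aryl groups trans) | CC(C)(C)OC(O[Mg]Br)=C1[C@@H](c2cc(OC)cc(OC)c2)[C@H](c2ccc(O[Si](C(C)C)(C(C)C)C(C)C)c(O[Si](C(C)C)(C(C)C)C(C)C)c2)C1(C)C | intermediate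
12 | tert-butyl (1S,2S,3S)-3-[3,4-bis(triisopropylsilyloxy)phenyl]-2-(3,5-dimethoxyphenyl)-4,4-dimethylcyclobutane-1-carboxylate | COc1cc(OC)cc(c1)[C@@H]1[C@H](C(=O)OC(C)(C)C)C(C)(C)[C@H]1c1ccc(O[Si](C(C)C)(C(C)C)C(C)C)c(O[Si](C(C)C)(C(C)C)C(C)C)c1 | intermediate
13 | (1S,2S,3S)-3-[3,4-bis(triisopropylsilyloxy)phenyl]-2-(3,5-dimethoxyphenyl)-4,4-dimethylcyclobutane-1-carboxylic acid | COc1cc(OC)cc(c1)[C@@H]1[C@H](C(=O)O)C(C)(C)[C@H]1c1ccc(O[Si](C(C)C)(C(C)C)C(C)C)c(O[Si](C(C)C)(C(C)C)C(C)C)c1 | intermediate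
14 | (2S,2aS,7aS)-2-[3,4-bis(triisopropylsilyloxy)phenyl]-4,6-dimethoxy-1,1-dimethyl-1,2,2a,7a-tetrahydro-7H-cyclobuta[a]inden-7-one | COc1cc(OC)c2c(c1)[C@@H]1[C@H](C2=O)C(C)(C)[C@H]1c1ccc(O[Si](C(C)C)(C(C)C)C(C)C)c(O[Si](C(C)C)(C(C)C)C(C)C)c1 | intermediate
15 | (2S,2aR,7aS)-2-[3,4-bis(triisopropylsilyloxy)phenyl]-4,6-dimethoxy-1,1-dimethyl-2,2a,7,7a-tetrahydro-1H-cyclobuta[a]indene | COc1cc(OC)c2c(c1)[C@@H]1[C@H](C2)C(C)(C)[C@H]1c1ccc(O[Si](C(C)C)(C(C)C)C(C)C)c(O[Si](C(C)C)(C(C)C)C(C)C)c1 | intermediate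
16 | 3-bromo derivative of 15, (2S,2aR,7aS) | COc1cc(OC)c2c(c1Br)[C@@H]1[C@H](C2)C(C)(C)[C@H]1c1ccc(O[Si](C(C)C)(C(C)C)C(C)C)c(O[Si](C(C)C)(C(C)C)C(C)C)c1 | intermediate
17 | 3-lithio derivative of 15, (2S,2aR,7aS) | COc1cc(OC)c2c(c1[Li])[C@@H]1[C@H](C2)C(C)(C)[C@H]1c1ccc(O[Si](C(C)C)(C(C)C)C(C)C)c(O[Si](C(C)C)(C(C)C)C(C)C)c1 | intermediate
18 | 3-(3-methylbut-2-en-1-yl) derivative of 15, (2S,2aR,7aS) | COc1cc(OC)c2c(c1CC=C(C)C)[C@@H]1[C@H](C2)C(C)(C)[C@H]1c1ccc(O[Si](C(C)C)(C(C)C)C(C)C)c(O[Si](C(C)C)(C(C)C)C(C)C)c1 | intermediate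
19 | 4-[(2S,2aR,7aS)-4,6-dimethoxy-1,1-dimethyl-3-(3-methylbut-2-en-1-yl)-2,2a,7,7a-tetrahydro-1H-cyclobuta[a]inden-2-yl]benzene-1,2-diol | COc1cc(OC)c2c(c1CC=C(C)C)[C@@H]1[C@H](C2)C(C)(C)[C@H]1c1ccc(O)c(O)c1 | target

**Step count**
- Total steps: 10.
- Longest linear sequence: 9 (steps 1–4 and 6–10, starting from 1).

**Steps most likely to fail**

Step 3. The α-carbon of 4 is neopentylic, so C-trifluoroacetylation or the attack on the azide may stall. The fallback sets out from 4 and comes back at 6, and it replaces diazo transfer by a Bamford–Stevens route. KHMDS with 2-(phenylsulfonyl)-3-phenyloxaziridine hydroxylates the enolate of 4 to tert-butyl (E)-5-(3,5-dimethoxyphenyl)-2-hydroxy-3,3-dimethylpent-4-enoate F1. Dess–Martin periodinane oxidises this to tert-butyl (E)-5-(3,5-dimethoxyphenyl)-3,3-dimethyl-2-oxopent-4-enoate F2. TsNHNH2 (cat. TsOH, toluene, 60 °C) condenses with the activated ketone to give the tosylhydrazone F3. Et3N/DBU in CH2Cl2 then expels sulfinate and gives 6.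

Step 4. The carbene may undergo a 1,2-styryl or 1,2-methyl shift instead of closing, the gem-dimethyl group may erode the ee, or 7 may be too labile to handle. The fallback sets out from 3 and 9 and comes back at 12, and it builds the cyclobutane by an intermolecular crossed [2+2] instead.
- Heck reaction of 3 with tert-butyl acrylate gives tert-butyl (E)-3-(3,5-dimethoxyphenyl)prop-2-enoate F4.
- Suzuki coupling of 9 with 2-methylprop-1-enylboronic acid pinacol ester gives 4-(2-methylprop-1-enyl)-1,2-bis(triisopropylsilyloxy)benzene F5.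
- Visible-light triplet-sensitised [2+2] of F4 with F5 under a chiral oxazaborolidine Lewis acid joins the two non-benzylic carbons first. It then closes between the benzylic carbons to give the all-trans cyclobutane tert-butyl (1R,2S,3S)-3-[3,4-bis(triisopropylsilyloxy)phenyl]-2-(3,5-dimethoxyphenyl)-4,4-dimethylcyclobutane-1-carboxylate F6.
- LDA converts F6 into the lithium enolate F7. BHT protonates F7 from the face away from the dimethoxyphenyl group and returns 12.

Step 6. The bridgehead carbon is flanked by a quaternary centre, so aryl transfer from copper may be slow, and direct attack on the ester or isomerisation of 7 may compete. The fallback sets out from 7 and 9 and comes back at 12, and it replaces the polar arylation by a radical cross-coupling. HBr in Et2O at −78 °C opens the central bond of 7 to tert-butyl (1S,2S,3S)-3-bromo-2-(3,5-dimethoxyphenyl)-4,4-dimethylcyclobutane-1-carboxylate F8. Ni-catalysed reductive cross-electrophile coupling of F8 with 9 (NiBr2·glyme, dtbbpy, Zn, NaI, DMA) runs through the planar C3 radical. That radical is arylated on the face anti to the neighbouring aryl group and gives 12. Any C1 epimer is funnelled into 14 in step 7, because only the cis acid can cyclise.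

**Further compounds**
F1 | step 3 | tert-butyl (E)-5-(3,5-dimethoxyphenyl)-2-hydroxy-3,3-dimethylpent-4-enoate (racemic) | COc1cc(/C=C/C(C)(C)C(O)C(=O)OC(C)(C)C)cc(OC)c1
F2 | step 3 | tert-butyl (E)-5-(3,5-dimethoxyphenyl)-3,3-dimethyl-2-oxopent-4-enoate | COc1cc(/C=C/C(C)(C)C(=O)C(=O)OC(C)(C)C)cc(OC)c1
F3 | step 3 | tosylhydrazone of F2 | COc1cc(/C=C/C(C)(C)C(=NNS(=O)(=O)c2ccc(C)cc2)C(=O)OC(C)(C)C)cc(OC)c1
F4 | step 4 | tert-butyl (E)-3-(3,5-dimethoxyphenyl)prop-2-enoate | COc1cc(/C=C/C(=O)OC(C)(C)C)cc(OC)c1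
F5 | step 4 | 4-(2-methylprop-1-enyl)-1,2-bis(triisopropylsilyloxy)benzene | CC(C)=Cc1ccc(O[Si](C(C)C)(C(C)C)C(C)C)c(O[Si](C(C)C)(C(C)C)C(C)C)c1
F6 | step 4 | tert-butyl (1R,2S,3S)-3-[3,4-bis(triisopropylsilyloxy)phenyl]-2-(3,5-dimethoxyphenyl)-4,4-dimethylcyclobutane-1-carboxylate (C1 epimer of 12) | COc1cc(OC)cc(c1)[C@@H]1[C@@H](C(=O)OC(C)(C)C)C(C)(C)[C@H]1c1ccc(O[Si](C(C)C)(C(C)C)C(C)C)c(O[Si](C(C)C)(C(C)C)C(C)C)c1
F7 | step 4 | lithium enolate of F6 and 12 | CC(C)(C)OC(O[Li])=C1[C@@H](c2cc(OC)cc(OC)c2)[C@H](c2ccc(O[Si](C(C)C)(C(C)C)C(C)C)c(O[Si](C(C)C)(C(C)C)C(C)C)c2)C1(C)C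
F8 | step 6 | tert-butyl (1S,2S,3S)-3-bromo-2-(3,5-dimethoxyphenyl)-4,4-dimethylcyclobutane-1-carboxylate | COc1cc(OC)cc(c1)[C@@H]1[C@H](C(=O)OC(C)(C)C)C(C)(C)[C@H]1Br
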